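**Retrosynthetic overview**
- The (Z)-4-hydroxycinnamate is made last, on the C19 alcohol, by a Z-selective Horner–Wadsworth–Emmons reaction of its diphenylphosphonoacetate.
- The 2-substituted butadiene comes from ethylene–alkyne metathesis of a terminal alkyne, itself made from the C13 aldehyde (Seyferth–Gilbert).
- Key C12–C13 bond: the C12 aldehyde carbon is joined to C13, which is itself a carbonyl carbon in the product, by a formyl anion equivalent (methoxymethylene ylide). The C12 oxygen is lost in the same step.
- The C12 aldehyde comes from permanganate cleavage of the andrographolide side chain; the C3 oxygen is removed by radical deoxygenation of the 3,19-cyclic thionocarbonate.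
- No ring is formed: rings A and B and the four stereocentres C4, C5, C9 and C10 are taken intact from andrographolide.

Assumption: andrographolide, the bulk ent-labdane from Andrographis paniculata sold cheaply by the usual suppliers, counts as a commercial starting material; labdane numbering is used (C19 = the CH2O group on C4, cis to the C10 methyl).

**Route**

Step 1
Reactants: 1 andrographolide
Product: 2 (3R,4R,5S,9R,10S)-3,19-dihydroxy-13,14,15,16-tetranor-ent-labd-8(17)-en-12-al
Conditions: KMnO4 (1.4 equiv), THF/H2O (10:1), 0 °C, 30 min; NaHSO3 quench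
Reagents that add atoms: potassium permanganate, [K+].[O-][Mn](=O)(=O)=O
Why: Permanganate oxidative cleavage of an alkene (Lemieux–von Rudloff type): permanganate adds fastest to the electron-poor conjugated C12=C13 bond of the alkylidene lactone and the manganate ester collapses to the C12 aldehyde and the keto-lactone, while the hindered unactivated 8(17)-methylidene and the alcohols react much more slowly at 0 °C with a limited amount of oxidant; no stereocentre is formed and C9 (β to the new carbonyl) cannot epimerise.

Step 2
Reactants: 2 the diol aldehyde; 3 (methoxymethyl)triphenylphosphonium chloride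
Product: 4 (12E/Z)-13-methoxy-14,15,16-trinor-ent-labda-8(17),12-diene-3,19-diol
Conditions: 3 (4 equiv), KOtBu (3.9 equiv), THF, 0 °C; then 2, 0 → 23 °C
Reagents that add atoms: 3 (methoxymethyl)triphenylphosphonium chloride, COC[P+](c1ccccc1)(c1ccccc1)c1ccccc1.[Cl-]
Why: Wittig methoxymethylenation (Levine–Wittig homologation): the α-methoxy ylide is a formyl anion equivalent, so C13, a carbon that is itself a carbonyl carbon in 9, attacks the electrophilic aldehyde carbon C12 and the C12 oxygen leaves as Ph3P=O in the same step, giving the enol ether as an E/Z mixture that converges on hydrolysis, while the two hydroxyls only consume extra ylide and no stereocentre is touched.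

Step 3
Reactants: 4 the enol ether diol; 5 1,1'-thiocarbonyldiimidazole
Product: 6 3,19-O-thiocarbonyl derivative of 4 (cyclic thionocarbonate)
Conditions: 5 (1.2 equiv), DMAP (0.1 equiv), THF, 65 °C
Reagents that add atoms: 5 1,1'-thiocarbonyldiimidazole, S=C(n1ccnc1)n1ccnc1
Why: Cyclic thionocarbonate formation with thiocarbonyldiimidazole: the primary C19 hydroxyl is thioacylated first and the adjacent 3-hydroxyl then closes the six-membered 1,3-dioxane-2-thione across C3–C4–C19 (the same diol forms a six-membered acetonide readily), the enol ether being inert to the mild base.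

Step 4
Reactants: 6 the cyclic thionocarbonate
Product: 9 (4R,5S,9R,10S)-19-hydroxy-14,15,16-trinor-ent-labd-8(17)-en-13-al, via stannyl thiocarbonate 7 (not isolated), via enol ether alcohol 8 (not isolated)
Conditions: Bu3SnH (2 equiv, slow addition), AIBN (0.2 equiv), toluene, 110 °C; then 1 M HCl, THF, 23 °C
Reagents that add atoms: water, O
Why: Barton–McCombie-type radical deoxygenation of a cyclic thionocarbonate: Bu3Sn radical adds to sulfur and the adduct fragments to the secondary C3 radical in preference to the primary neopentyl C19 radical, so C3 is reduced while C19 keeps its oxygen as an S-stannyl thiocarbonate, which aqueous HCl cleaves with loss of COS while also hydrolysing the enol ether to the aldehyde; C3 ceases to be a stereocentre and C4, C5, C9 and C10 are untouched.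

Step 5
Reactants: 9 the C13 aldehyde; 10 dimethyl (1-diazo-2-oxopropyl)phosphonate
Product: 11 (4R,5S,9R,10S)-15,16-dinor-ent-labd-8(17)-en-13-yn-19-ol
Conditions: 10 (1.5 equiv), K2CO3 (2 equiv), MeOH, 0 → 23 °C
Reagents that add atoms: 10 dimethyl (1-diazo-2-oxopropyl)phosphonate, CC(=O)C(=[N+]=[N-])P(=O)(OC)OC
Why: Seyferth–Gilbert homologation in the Ohira–Bestmann form: methanolysis of 10 releases dimethyl (diazomethyl)phosphonate, whose anion adds to the aldehyde, eliminates phosphate and loses N2 with a 1,2-hydride shift to give the terminal alkyne under K2CO3/MeOH conditions that the enolisable aldehyde, the free alcohol and the 8(17)-alkene tolerate.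

Step 6
Reactants: 11 the terminal alkyne; 12 ethylene
Product: 13 (4R,5S,9R,10S)-ent-labda-8(17),13(16),14-trien-19-ol
Conditions: second-generation Grubbs catalyst RuCl2(=CHPh)(H2IMes)(PCy3) (5 mol %), ethylene (1 atm), toluene, 80 °C
Reagents that add atoms: 12 ethylene, C=C
Why: Ethylene–alkyne cross enyne metathesis (Mori): the ruthenium methylidene adds across the terminal alkyne and the vinylcarbene formed is turned over by ethylene, which delivers the 2-substituted 1,3-butadiene regiospecifically with no co-product, while the hindered 1,1-disubstituted 8(17)-alkene is not a competent partner and the ethylene atmosphere suppresses alkyne oligomerisation; no stereocentre is formed.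

Step 7
Reactants: 13 the trienol; 14 bromoacetyl bromide; 15 diphenyl phosphite
Product: 17 ent-labda-8(17),13(16),14-trien-19-yl (diphenoxyphosphoryl)acetate, via bromoacetate 16 (not isolated)
Conditions: 14 (1.2 equiv), pyridine (1.3 equiv), CH2Cl2, 0 °C; then 15 (1.5 equiv), Et3N (2 equiv), 0 → 23 °C
Reagents that add atoms: 14 bromoacetyl bromide, O=C(Br)CBr; 15 diphenyl phosphite, O=[PH](Oc1ccccc1)Oc1ccccc1
Why: O-acylation followed by Michaelis–Becker phosphonylation: the neopentyl C19 alcohol is acylated by the reactive acid bromide with pyridine scavenging HBr away from the diene, and the triethylammonium salt of diphenyl phosphite then displaces the activated α-bromide, which is the standard way to make diaryl phosphonoacetates.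

Step 8
Reactants: 17 the phosphonoacetate; 18 4-(tert-butyldimethylsilyloxy)benzaldehyde
Product: 20 ent-labda-8(17),13(16),14-trien-19-yl (2Z)-3-(4-hydroxyphenyl)prop-2-enoate (the target), via silyl ether 19 (not isolated)
Conditions: NaH (1.05 equiv), THF, 0 °C; 18, −78 → −20 °C; then AcOH (1.5 equiv), Bu4NF (1.2 equiv), 0 °C
Reagents that add atoms: 18 4-(tert-butyldimethylsilyloxy)benzaldehyde, O=Cc1ccc(O[Si](C)(C)C(C)(C)C)cc1
Why: Z-selective Horner–Wadsworth–Emmons olefination of the Ando type followed by fluoride desilylation: the electron-poor diaryl phosphonate makes the syn oxaphosphetane collapse faster than it equilibrates, so the (Z)-cinnamate is the kinetic product (about 9:1 with aryl aldehydes, helped by the bulky ester, the minor E isomer being removed by chromatography), and acetic-acid-buffered fluoride then cleaves only the aryl silyl ether without isomerising the alkene.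

**Compound list**

1 | andrographolide | O[C@@H]1COC(=O)/C1=C/C[C@@H]1C(=C)CC[C@@H]2[C@](C)(CO)[C@H](O)CC[C@@]12C | starting material
2 | (3R,4R,5S,9R,10S)-3,19-dihydroxy-13,14,15,16-tetranor-ent-labd-8(17)-en-12-al | O=CC[C@@H]1C(=C)CC[C@@H]2[C@](C)(CO)[C@H](O)CC[C@@]12C | intermediate
3 | (methoxymethyl)triphenylphosphonium chloride | COC[P+](c1ccccc1)(c1ccccc1)c1ccccc1.[Cl-] | starting material
4 | (12E)-13-methoxy-14,15,16-trinor-ent-labda-8(17),12-diene-3,19-diol (3R,4R,5S,9R,10S; the 12Z isomer forms alongside and is carried on) | CO/C=C/C[C@@H]1C(=C)CC[C@@H]2[C@](C)(CO)[C@H](O)CC[C@@]12C | intermediate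
5 | 1,1'-thiocarbonyldiimidazole | S=C(n1ccnc1)n1ccnc1 | starting material
6 | 3,19-O-thiocarbonyl derivative of 4 (six-membered cyclic thionocarbonate across C3-C4-C19; 12E shown) | CO/C=C/C[C@@H]1C(=C)CC[C@@H]2[C@]3(C)COC(=S)O[C@@H]3CC[C@@]12C | intermediate
7 | O-[(12E)-13-methoxy-14,15,16-trinor-ent-labda-8(17),12-dien-19-yl] S-(tributylstannyl) thiocarbonate | CO/C=C/C[C@@H]1C(=C)CC[C@@H]2[C@](C)(COC(=O)S[Sn](CCCC)(CCCC)CCCC)CCC[C@@]12C | intermediate (not isolated)
8 | (12E)-13-methoxy-14,15,16-trinor-ent-labda-8(17),12-dien-19-ol | CO/C=C/C[C@@H]1C(=C)CC[C@@H]2[C@](C)(CO)CCC[C@@]12C | intermediate (not isolated)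
9 | (4R,5S,9R,10S)-19-hydroxy-14,15,16-trinor-ent-labd-8(17)-en-13-al | O=CCC[C@@H]1C(=C)CC[C@@H]2[C@](C)(CO)CCC[C@@]12C | intermediate
10 | dimethyl (1-diazo-2-oxopropyl)phosphonate (Ohira–Bestmann reagent) | CC(=O)C(=[N+]=[N-])P(=O)(OC)OC | starting material
11 | (4R,5S,9R,10S)-15,16-dinor-ent-labd-8(17)-en-13-yn-19-ol | C#CCC[C@@H]1C(=C)CC[C@@H]2[C@](C)(CO)CCC[C@@]12C | intermediate
12 | ethylene | C=C | starting material
13 | (4R,5S,9R,10S)-ent-labda-8(17),13(16),14-trien-19-ol | C=CC(=C)CC[C@@H]1C(=C)CC[C@@H]2[C@](C)(CO)CCC[C@@]12C | intermediate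
14 | bromoacetyl bromide | O=C(Br)CBr | starting material
15 | diphenyl phosphite | O=[PH](Oc1ccccc1)Oc1ccccc1 | starting material
16 | ent-labda-8(17),13(16),14-trien-19-yl bromoacetate | C=CC(=C)CC[C@@H]1C(=C)CC[C@@H]2[C@](C)(COC(=O)CBr)CCC[C@@]12C | intermediate (not isolated)
17 | ent-labda-8(17),13(16),14-trien-19-yl (diphenoxyphosphoryl)acetate | C=CC(=C)CC[C@@H]1C(=C)CC[C@@H]2[C@](C)(COC(=O)CP(=O)(Oc3ccccc3)Oc3ccccc3)CCC[C@@]12C | intermediate
18 | 4-(tert-butyldimethylsilyloxy)benzaldehyde | O=Cc1ccc(O[Si](C)(C)C(C)(C)C)cc1 | starting material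
19 | ent-labda-8(17),13(16),14-trien-19-yl (2Z)-3-[4-(tert-butyldimethylsilyloxy)phenyl]prop-2-enoate | C=CC(=C)CC[C@@H]1C(=C)CC[C@@H]2[C@](C)(COC(=O)/C=C\c3ccc(O[Si](C)(C)C(C)(C)C)cc3)CCC[C@@]12C | intermediate (not isolated)
20 | ent-labda-8(17),13(16),14-trien-19-yl (2Z)-3-(4-hydroxyphenyl)prop-2-enoate (CNP0131099.2) | C=CC(=C)CC[C@@H]1C(=C)CC[C@@H]2[C@](C)(COC(=O)/C=C\c3ccc(O)cc3)CCC[C@@]12C | target

**Step count and risks**

Total step count: 8. Longest linear sequence: 8 steps from 1.

The three steps most likely to fail:

Step 1 (chemoselective cleavage). Permanganate may over-oxidise aldehyde 2 to the acid or attack the 8(17)-alkene. The fallback sets out from 1 and separates the two events. Nucleophilic (Weitz–Scheffer) epoxidation with tBuOOH and DBU in CH2Cl2 at 0 °C touches only the electron-poor C12=C13 bond and gives 12,13-epoxyandrographolide F1 (either trans-epoxide diastereomer serves). H5IO6 in THF/H2O then cleaves the epoxide without affecting isolated alkenes or aldehydes, and the route is rejoined at 2.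

Step 4 (regioselective deoxygenation). The six-membered thionocarbonate may be reduced without fragmenting, or cleave partly towards C19. The fallback sets out from 4 and differentiates the two hydroxyls stepwise. TBSCl and imidazole in DMF silylate the primary C19 hydroxyl to give the 19-O-silyl ether F2. NaH, CS2 and MeI convert the 3-hydroxyl into the S-methyl xanthate F3. Bu3SnH and AIBN in toluene at 110 °C give the 3-deoxy silyl ether F4. Finally 1 M HCl in THF removes the silyl group and hydrolyses the enol ether, rejoining the route at 9.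

Step 6 (enyne metathesis). The unactivated alkyne may oligomerise or the catalyst may stall. The fallback sets out from 11 and builds the diene by cross-coupling. α-Selective hydroalumination (iBu2AlH, Ni(dppp)Cl2 3 mol %, THF; one extra equivalent of hydride for the hydroxyl) followed by N-iodosuccinimide gives the 2-iodo-1-alkene F5. Stille coupling with tributyl(vinyl)stannane (Pd(PPh3)4, DMF, 60 °C) then rejoins the route at 13.

**Further compounds**

F1 | step 1 | 12,13-epoxyandrographolide (spiro trans-epoxide of the lactone alkylidene) | O[C@@H]1COC(=O)[C@]12O[C@@H]2C[C@@H]1C(=C)CC[C@@H]2[C@](C)(CO)[C@H](O)CC[C@@]12C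
F2 | step 4 | (12E)-19-(tert-butyldimethylsilyloxy)-13-methoxy-14,15,16-trinor-ent-labda-8(17),12-dien-3-ol | CO/C=C/C[C@@H]1C(=C)CC[C@@H]2[C@](C)(CO[Si](C)(C)C(C)(C)C)[C@H](O)CC[C@@]12C
F3 | step 4 | O-3 S-methyl xanthate of F2 | CO/C=C/C[C@@H]1C(=C)CC[C@@H]2[C@](C)(CO[Si](C)(C)C(C)(C)C)[C@H](OC(=S)SC)CC[C@@]12C
F4 | step 4 | (12E)-19-(tert-butyldimethylsilyloxy)-13-methoxy-14,15,16-trinor-ent-labda-8(17),12-diene | CO/C=C/C[C@@H]1C(=C)CC[C@@H]2[C@](C)(CO[Si](C)(C)C(C)(C)C)CCC[C@@]12C
F5 | step 6 | 13-iodo-15,16-dinor-ent-labda-8(17),13-dien-19-ol | C=C(I)CC[C@@H]1C(=C)CC[C@@H]2[C@](C)(CO)CCC[C@@]12C
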